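**Assumption:** the target has no stereocentres (it is achiral and exists as a largely enolised β-diketone), so no stereocontrol is needed. The route has not been run; conditions are by analogy to known reaction types.

## Retrosynthetic overview

1. The β-diketone is closed last at ArB–CO | CH2–CO–ArA: the enolate of the ring-A methyl ketone is acylated by the ring-B salicylic acid (as its acyl imidazolide).
2. The ring-B acid comes from 2,2-dimethyl-2H-chromen-7-ol by ortho-carboxylation at C6. Carboxylating after annulation fixes the linear 6-acyl-7-hydroxy pattern.
3. The chromenol comes from resorcinol + prenal in one desymmetrising annulation through an o-quinone methide. This is the only ring formed in the synthesis, and it is made first.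
4. The ring-A ketone comes from 4'-hydroxyacetophenone by direct ortho-C-prenylation.
5. No protecting groups are used.

## Route

**Step 1 (key step)**
Reactants: 1 resorcinol (benzene-1,3-diol); 2 3-methylbut-2-enal (prenal)
Product: 3 2,2-dimethyl-2H-chromen-7-ol
Conditions: 2 (1 equiv, slow addition), 1 (3 equiv), pyridine, 140 °C (sealed), 12 h; aqueous wash removes excess 1; SiO2 with 1% Et3N
Reagents that add atoms: 3-methylbut-2-enal (2), CC(C)=CC=O
Why: Pyridine-mediated phenol–enal chromenylation (formal [3+3]: ortho-C aldol-type addition, dehydration to a dearomatised o-quinone methide, oxa-6π electrocyclisation) desymmetrises C2v resorcinol in one operation; attack at C4 (ortho to one OH, para to the other) rather than the hindered C2 gives the 7-hydroxy isomer, and excess resorcinol suppresses double annulation.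

**Step 2**
Reactants: 3 2,2-dimethyl-2H-chromen-7-ol; 4 methylmagnesium carbonate (MMC, Stiles reagent)
Product: 5 7-hydroxy-2,2-dimethyl-2H-chromene-6-carboxylic acid
Conditions: MMC (2 M in DMF, 8 equiv), 120 °C, N2, 4 h; then ice-cold 10% aq. citric acid
Reagents that add atoms: methylmagnesium carbonate (4), COC(=O)O[Mg]OC (delivers CO2)
Why: Kolbe–Schmitt-type ortho-carboxylation driven by the magnesium salicylate chelate; C6 (ortho to the OH, para to the ring oxygen) is favoured over C8, which sits between two oxygens, as in olivetol → olivetolic acid, and the all-basic medium spares the acid-labile chromene.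

**Step 3**
Reactants: 6 4'-hydroxyacetophenone; 7 prenyl bromide (1-bromo-3-methylbut-2-ene)
Product: 8 1-[4-hydroxy-3-(3-methylbut-2-en-1-yl)phenyl]ethan-1-one
Conditions: 7 (1.0 equiv), 10% aq. KOH, rt, 24 h; acidify; chromatography (recover 6 and the O-prenyl ether)
Reagents that add atoms: prenyl bromide (7), CC(C)=CCBr
Why: Direct phenoxide ortho-C-alkylation in water (hydrogen bonding to O disfavours O-alkylation; the ring attacks through a 6-prenylcyclohexa-2,4-dienone that tautomerises), and because the two ortho positions are equivalent only one mono-C-prenyl isomer can form; expect a modest yield (about 30%).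

**Step 4**
Reactants: 5 7-hydroxy-2,2-dimethyl-2H-chromene-6-carboxylic acid; 8 1-[4-hydroxy-3-(3-methylbut-2-en-1-yl)phenyl]ethan-1-one
Product: 9 Glyinflanin C, 1-(7-hydroxy-2,2-dimethyl-2H-chromen-6-yl)-3-[4-hydroxy-3-(3-methylbut-2-en-1-yl)phenyl]propane-1,3-dione
Conditions: (i) 5, CDI (1.1 equiv), THF, 0 °C → rt, 1 h; (ii) cannulate into 8 (1.3 equiv) + LiHMDS (6 equiv), THF, −78 → 0 °C, 3 h; (iii) cold 10% aq. citric acid
Reagents that add atoms: none (CDI and LiHMDS leave no atoms in the product)
Why: Crossed-Claisen-type C-acylation of a lithium ketone enolate by an acyl imidazolide, run on the unprotected lithium polyanions: the phenoxides are spectators, the enolate carbon is the most nucleophilic site, and the product is shielded as its β-diketonate; the o-phenoxide imidazolide reacts directly or via an o-quinone ketene, both giving the same product.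

## Compound list

1 | resorcinol | Oc1cccc(O)c1 | starting material
2 | 3-methylbut-2-enal (prenal) | CC(C)=CC=O | starting material
3 | 2,2-dimethyl-2H-chromen-7-ol | CC1(C)C=Cc2ccc(O)cc2O1 | intermediate
4 | methylmagnesium carbonate (MMC) | COC(=O)O[Mg]OC | starting material (commercial reagent, CO2 donor)
5 | 7-hydroxy-2,2-dimethyl-2H-chromene-6-carboxylic acid | CC1(C)C=Cc2cc(C(=O)O)c(O)cc2O1 | intermediate
6 | 4'-hydroxyacetophenone | CC(=O)c1ccc(O)cc1 | starting material
7 | prenyl bromide | CC(C)=CCBr | starting material
8 | 1-[4-hydroxy-3-(3-methylbut-2-en-1-yl)phenyl]ethan-1-one | CC(=O)c1ccc(O)c(CC=C(C)C)c1 | intermediate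
9 | Glyinflanin C | CC(C)=CCc1cc(C(=O)CC(=O)c2cc3c(cc2O)OC(C)(C)C=C3)ccc1O | target

## Summary

Total steps: 4. Longest linear sequence: 3 (steps 1 → 2 → 4, from resorcinol); step 3 is a one-step side branch.

Steps most likely to fail, with fallbacks:

1. **Step 4** (acylation with an unprotected o-hydroxyaroyl imidazolide and a phenolic ketone dianion: O-acylation, imidazolide self-condensation or incomplete enolisation are possible). Fallback: mask the ring-A phenol as the group that becomes the prenyl unit. Convert 6 to its 1,1-dimethylallyl ether (tert-butyl 2-methylbut-3-en-2-yl carbonate, Pd(PPh3)4), acylate that mono-enolate with the imidazolide of 5, then reveal the phenol and ortho-prenyl together by thermal aromatic Claisen rearrangement (PhMe, 110 °C). This also replaces step 3.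

2. **Step 2** (MMC carboxylation of a mono-phenol may stall or give some C8 acid). Fallback: carry the carbonyl in as a methyl ketone using acid-stable chroman chemistry. Make 2,2-dimethylchroman-7-ol from resorcinol + isoprene, acetylate at C6 (AcOH/BF3·OEt2), and dehydrogenate with DDQ to the 6-acetylchromene. Then close the diketone from the other side with methyl 4-(2-methylbut-3-en-2-yloxy)benzoate and LiHMDS, and finish by aromatic Claisen rearrangement.

3. **Step 1** (5-hydroxy regioisomer, double annulation, and an acid-sensitive product). Fallback: build the pyran ring by acylation and oxa-Michael addition instead. Resorcinol + 3-methylbut-2-enoic acid (MsOH/P2O5) gives 7-hydroxy-2,2-dimethylchroman-4-one as a single regioisomer; hydride reduction and mild dehydration then give 3.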